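A direct plan would open (R)-2-methyloxirane A1 at its CH2 group with (2,4,5-trimethoxyphenyl)magnesium bromide A2 and catalytic CuI to give (R)-1-(2,4,5-trimethoxyphenyl)propan-2-ol A3, then couple 1,2,4-trimethoxybenzene A4 to the benzylic C–H of A3 at an anode via the benzylic cation A5.
Weakest: (a) the anodic coupling would have to oxidise A3 beside excess A4 and a still more oxidisable product (doubly benzylic C–H), and is unproven in one cell;
(b) cation A5 would form next to the free C2 carbinol, where a 1,2-hydride shift or C1–C2 cleavage would erase, in the last step, the only stereocentre, the one bought with A1;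
(c) the two identical rings would reach C1 by two unrelated reactions, so the symmetry of C1 is not used.

**Retrosynthetic overview**
C1 carries two identical 2,4,5-trimethoxyphenyl rings and is not stereogenic; the only stereocentre is C2 of the CH(OH)CH3 end, so the route cuts C1–C2.
First both bought arene rings are set on the future C1 at once, by double Matteson homologation of Cl2CHBpin; no ring is formed in the route.
Then lithiation–borylation with (−)-sparteine-bound lithiated ethyl carbamate forms C1–C2 and sets C2; C–B oxidation gives the C2 hydroxyl.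
No cation arises at C1 beside the carbinol, nothing is oxidised at an electrode, and C2 is made by reagent control as the last C–C bond forms.

Key step: step 3

Remark: the SMILES fixes C2 as R; (−)-sparteine is taken as the commercial free base.

**Step 1**
Reactants: 1 1-bromo-2,4,5-trimethoxybenzene; 2 2-(dichloromethyl)-4,4,5,5-tetramethyl-1,3,2-dioxaborolane (Cl2CHBpin)
Product: 5 2-[bis(2,4,5-trimethoxyphenyl)methyl]-4,4,5,5-tetramethyl-1,3,2-dioxaborolane, via arylmagnesium bromide 3 (not isolated), via α-chloro boronic ester 4 (not isolated)
Conditions: 1 (2.2 equiv), Mg turnings (2.6 equiv), cat. I2, THF, 45 °C; then 2 (1.0 equiv) in THF, −78 °C → rt, 16 h; 45 °C, 2 h; aq. NH4Cl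
Reagents that add atoms: none
Why: Matteson homologation carried out twice on one boron atom: each equivalent of 3 adds to boron and the aryl group then shifts 1,2 from boron to carbon with loss of chloride, first to 4 and then to 5; the two aryl groups are identical, so the new carbon (C1 of the target) is not stereogenic and no selectivity is asked for.

**Step 2**
Reactants: 6 sodium ethoxide; 7 N,N-diisopropylcarbamoyl chloride
Product: 8 ethyl N,N-diisopropylcarbamate
Conditions: 6 (1.2 equiv), THF, 0 °C → reflux; aqueous work-up, distillation
Reagents that add atoms: none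
Why: Nucleophilic acyl substitution of the carbamoyl chloride by ethoxide (carbamate formation) should give the hindered carbamate that later directs the α-lithiation and serves as the leaving group; no stereocentre is involved.

**Step 3**
Reactants: 8 ethyl N,N-diisopropylcarbamate; 5 2-[bis(2,4,5-trimethoxyphenyl)methyl]-4,4,5,5-tetramethyl-1,3,2-dioxaborolane
Product: 12 (2R)-1,1-bis(2,4,5-trimethoxyphenyl)propan-2-ol, via lithiated carbamate 9 (not isolated), via boronate complex 10 (not isolated), via secondary boronic ester 11 (not isolated)
Conditions: 8 (1.4 equiv), (−)-sparteine (1.4 equiv), s-BuLi (1.3 equiv), Et2O, −78 °C, 5 h; 5 (1.0 equiv) in THF, −78 °C, 2 h; MgBr2·OEt2 (2 equiv), −78 °C → reflux, 16 h; then THF, 2 M NaOH, 30% H2O2, 0 °C → rt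
Reagents that add atoms: hydrogen peroxide (OO)
Why: s-BuLi/(−)-sparteine should remove the pro-S hydrogen of the OCH2 group of 8 (carbamate-directed asymmetric deprotonation) to give the configurationally stable (S)-carbenoid 9, which adds to the boron of 5 with retention to give boronate complex 10; on warming with MgBr2 the bis(aryl)methyl group shifts 1,2 from boron to carbon anti to the leaving carbamate (inversion), which forms the C1–C2 bond in (R)-11, and alkaline H2O2 then replaces boron by hydroxyl with retention. The closest known reaction type is the lithiation–borylation–oxidation of lithiated primary alkyl carbamates with secondary and benzylic pinacol boronic esters (stereospecific 1,2-metallate rearrangement). No ring is closed. The only new stereocentre, C2, is controlled by the chiral diamine (reagent control) through three stereospecific events, retention, inversion and retention, which together lead to R; 5 is achiral, so there is no matched or mismatched case. The step needs addition of 9 to boron in preference to removal of the doubly benzylic α-boryl hydrogen of 5, and migration of carbon in preference to a pinacol oxygen: the first is secured by the fast boronate formation at −78 °C, by the low acidity of a methine between two electron-rich rings and by keeping s-BuLi below the amount of 8, the second by the high migratory aptitude of a benzylic carbon group.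

**Compound list**
1 | 1-bromo-2,4,5-trimethoxybenzene | COc1cc(OC)c(Br)cc1OC | starting material
2 | 2-(dichloromethyl)-4,4,5,5-tetramethyl-1,3,2-dioxaborolane | ClC(Cl)B1OC(C)(C)C(C)(C)O1 | starting material
3 | (2,4,5-trimethoxyphenyl)magnesium bromide | COc1cc(OC)c([Mg]Br)cc1OC | intermediate
4 | 2-[chloro(2,4,5-trimethoxyphenyl)methyl]-4,4,5,5-tetramethyl-1,3,2-dioxaborolane (racemic) | COc1cc(OC)c(C(Cl)B2OC(C)(C)C(C)(C)O2)cc1OC | intermediate
5 | 2-[bis(2,4,5-trimethoxyphenyl)methyl]-4,4,5,5-tetramethyl-1,3,2-dioxaborolane | COc1cc(OC)c(C(B2OC(C)(C)C(C)(C)O2)c2cc(OC)c(OC)cc2OC)cc1OC | intermediate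
6 | sodium ethoxide | CC[O-].[Na+] | starting material
7 | N,N-diisopropylcarbamoyl chloride | CC(C)N(C(C)C)C(=O)Cl | starting material
8 | ethyl N,N-diisopropylcarbamate | CCOC(=O)N(C(C)C)C(C)C | intermediate
9 | (S)-1-lithioethyl N,N-diisopropylcarbamate, as its (−)-sparteine complex (ligand not drawn) | C[C@H]([Li])OC(=O)N(C(C)C)C(C)C | intermediate
10 | lithium [bis(2,4,5-trimethoxyphenyl)methyl][(1S)-1-(N,N-diisopropylcarbamoyloxy)ethyl](pinacolato)borate | C[C@H]([B-]1(OC(C)(C)C(C)(C)O1)C(c1cc(OC)c(OC)cc1OC)c1cc(OC)c(OC)cc1OC)OC(=O)N(C(C)C)C(C)C.[Li+] | intermediate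
11 | 2-[(2R)-1,1-bis(2,4,5-trimethoxyphenyl)propan-2-yl]-4,4,5,5-tetramethyl-1,3,2-dioxaborolane | C[C@@H](B1OC(C)(C)C(C)(C)O1)C(c1cc(OC)c(OC)cc1OC)c1cc(OC)c(OC)cc1OC | intermediate
12 | (2R)-1,1-bis(2,4,5-trimethoxyphenyl)propan-2-ol | COc1cc(OC)c(C(c2cc(OC)c(OC)cc2OC)[C@@H](C)O)cc1OC | target

**Step count**
Total step count: 3. Longest linear sequence: 2 steps (1 → 5 → 12; the branch 6 → 8 → 12 is equally long).

**Steps most likely to fail**

Step 3. The diamine-bound carbenoid 9 may add too slowly to the crowded boron of 5, or the 1,2-shift in 10 may stall, so that 9 decomposes on warming and unchanged 5 is oxidised in the work-up. A complexation that only proceeds at higher temperature would also cost configurational purity. The fallback sets out from 3 and returns at 12. Three equivalents of 3 would be added to methyl (R)-lactate in THF (one is spent on the hydroxyl) to give (2R)-1,1-bis(2,4,5-trimethoxyphenyl)propane-1,2-diol F1, with the stereocentre taken from the chiral pool. Ionic hydrogenation of F1 with excess Et3SiH and CF3CO2H in CH2Cl2 at low temperature, with the silane present before the acid is added so that hydride capture of the doubly stabilised diarylmethyl cation outpaces a pinacol-type shift, followed by a basic methanolic work-up, would remove the tertiary dibenzylic hydroxyl and give 12.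

Step 1. The second boron-to-carbon aryl shift may be slow on the crowded, ortho-methoxy-substituted boronate, so that the reaction stops at 4, which ionises and is lost on work-up; 5 may also lose boron on silica. The fallback sets out from 3 and returns at 5. Addition of 3 to 2,4,5-trimethoxybenzonitrile and acid hydrolysis would give bis(2,4,5-trimethoxyphenyl)methanone F2. Condensation with p-toluenesulfonyl hydrazide would give its N-tosylhydrazone F3. Heating F3 with B2pin2 and NaOMe in toluene (Bamford–Stevens generation of the diaryldiazomethane and its reductive borylation) would give 5.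

Step 2. Acylation of ethoxide by the hindered carbamoyl chloride may be incomplete, the fairly volatile carbamate may be lost on isolation, and downstream the carbamate may leave too slowly from the crowded boronate. The fallback sets out from 6 and returns at 11. Acylation of 6 with 2,4,6-triisopropylbenzoyl chloride would give ethyl 2,4,6-triisopropylbenzoate F4, a non-volatile carbenoid precursor with a better leaving group. s-BuLi/(−)-sparteine in Et2O at −78 °C would give (S)-1-lithioethyl 2,4,6-triisopropylbenzoate F5 with the same sense of induction. With 5 this would give boronate complex F6, and the 1,2-shift with loss of the benzoate would return to 11.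

**Further compounds**
F1 | step 3 | (2R)-1,1-bis(2,4,5-trimethoxyphenyl)propane-1,2-diol | C[C@@H](O)C(O)(c1cc(OC)c(OC)cc1OC)c1cc(OC)c(OC)cc1OC
F2 | step 1 | bis(2,4,5-trimethoxyphenyl)methanone | COc1cc(OC)c(C(=O)c2cc(OC)c(OC)cc2OC)cc1OC
F3 | step 1 | N'-[bis(2,4,5-trimethoxyphenyl)methylidene]-4-methylbenzenesulfonohydrazide | COc1cc(OC)c(C(=NNS(=O)(=O)c2ccc(C)cc2)c2cc(OC)c(OC)cc2OC)cc1OC
F4 | step 2 | ethyl 2,4,6-triisopropylbenzoate | CCOC(=O)c1c(C(C)C)cc(C(C)C)cc1C(C)C
F5 | step 2 | (S)-1-lithioethyl 2,4,6-triisopropylbenzoate, as its (−)-sparteine complex (ligand not drawn) | C[C@H]([Li])OC(=O)c1c(C(C)C)cc(C(C)C)cc1C(C)C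
F6 | step 2 | lithium [bis(2,4,5-trimethoxyphenyl)methyl][(1S)-1-(2,4,6-triisopropylbenzoyloxy)ethyl](pinacolato)borate | C[C@H]([B-]1(OC(C)(C)C(C)(C)O1)C(c1cc(OC)c(OC)cc1OC)c1cc(OC)c(OC)cc1OC)OC(=O)c1c(C(C)C)cc(C(C)C)cc1C(C)C.[Li+]
A1 | direct plan | (R)-2-methyloxirane | C[C@@H]1CO1
A2 | direct plan | (2,4,5-trimethoxyphenyl)magnesium bromide | COc1cc(OC)c([Mg]Br)cc1OC
A3 | direct plan | (R)-1-(2,4,5-trimethoxyphenyl)propan-2-ol | COc1cc(OC)c(C[C@@H](C)O)cc1OC
A4 | direct plan | 1,2,4-trimethoxybenzene | COc1ccc(OC)c(OC)c1
A5 | direct plan | (2R)-2-hydroxy-1-(2,4,5-trimethoxyphenyl)propan-1-ylium | COc1cc(OC)c([CH+][C@@H](C)O)cc1OC
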